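**Plan**

1. Retrosynthetic cuts, in order: the five O–benzyl bonds (every phenol is masked as a benzyl ether, the 7-methyl ether is left alone); the C2–C1' bond between pyranone ring C of the methoxychromone and the central phenol ring B; the C–B bond on ring B (made from C–Cl); the hindered C3–aryl bond of the apigenin unit (3-iodoflavone plus arylboronic acid); the O1–C2 and C2–C3 bonds of the methoxychromone (acetophenone plus a one-carbon unit).
2. Forward order: apigenin supplies its three rings intact and is benzylated, iodinated at C3, coupled to the chlorinated ring B and borylated. In parallel, ring C of the methoxychromone is closed on a mono-benzylated 2,6-dihydroxy-4-methoxyacetophenone. The halves are then joined at C2 and all benzyl groups are removed.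
3. Enabling feature: ring C of the chromone has a C2–H on a C2=C3 bond polarised by O1 and the C4 carbonyl (a vinylogous ester). An aryl–palladium species therefore delivers aryl to C2 and palladium to C3 (C4 enolate), and loss of the C2 and C3 hydrogens restores the pyranone. The chromone needs no activating group, and the 7-methoxy group enters with it, so no late selective methylation among six oxygens is needed.
4. Stereochemistry: the target has no stereocentre. The only sp3 centre of the route (C2 of a transient flavanone) is erased in the same flask.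

Key step: step 7

Assumption: the axis between C3 of the apigenin unit and ring B is drawn without configuration and is treated as not configurationally fixed, so no stereocontrol is planned; [2-(benzyloxy)-5-chlorophenyl]boronic acid is taken as purchasable.

**Route**

Step 1
Reactants: 1 1-(2,6-dihydroxy-4-methoxyphenyl)ethanone
Product: 2 1-[2-(benzyloxy)-6-hydroxy-4-methoxyphenyl]ethanone
Conditions: BnBr (1.05 equiv), K2CO3, acetone, reflux
Reagents that add atoms: benzyl bromide, BrCc1ccccc1
Why: Williamson etherification of one of the two equivalent phenols should stop at the mono-ether, because the remaining hydroxyl is locked in a hydrogen bond to the acetyl carbonyl and is far less nucleophilic.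

Step 2
Reactants: 2 1-[2-(benzyloxy)-6-hydroxy-4-methoxyphenyl]ethanone
Product: 4 5-(benzyloxy)-7-methoxy-4H-chromen-4-one, via enaminone 3 (not isolated)
Conditions: Me2NCH(OMe)2, toluene, 100 °C; then conc. HCl, CH2Cl2, rt
Reagents that add atoms: N,N-dimethylformamide dimethyl acetal, COC(OC)N(C)C
Why: Enaminone formation at the methyl ketone followed by acid-promoted addition–elimination of the free phenol with loss of dimethylamine (enaminone chromone synthesis) should close ring C and leave C2 and C3 unsubstituted.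

Step 3
Reactants: 5 apigenin (5,7-dihydroxy-2-(4-hydroxyphenyl)-4H-chromen-4-one)
Product: 6 5,7-bis(benzyloxy)-2-[4-(benzyloxy)phenyl]-4H-chromen-4-one
Conditions: BnBr (4 equiv), K2CO3, Bu4NI (cat.), DMF, 80 °C
Reagents that add atoms: benzyl bromide, BrCc1ccccc1
Why: Exhaustive Williamson etherification should protect all three phenols, with heat and excess halide driving alkylation of the chelated 5-hydroxyl.

Step 4
Reactants: 6 5,7-bis(benzyloxy)-2-[4-(benzyloxy)phenyl]-4H-chromen-4-one
Product: 8 5,7-bis(benzyloxy)-2-[4-(benzyloxy)phenyl]-3-iodo-4H-chromen-4-one, via 3-lithioflavone 7 (not isolated)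
Conditions: LiN(iPr)2, THF, −78 °C; then I2, THF, −78 °C to rt
Reagents that add atoms: iodine, II
Why: Carbonyl-directed deprotonation of the only vinylic C–H (C3) and iodine quench (lithiation–iodination) should fix the halogen at C3 and avoid electrophilic iodination of the electron-rich C6 and C8 positions of ring A.

Step 5
Reactants: 8 5,7-bis(benzyloxy)-2-[4-(benzyloxy)phenyl]-3-iodo-4H-chromen-4-one; 9 [2-(benzyloxy)-5-chlorophenyl]boronic acid
Product: 10 5,7-bis(benzyloxy)-3-[2-(benzyloxy)-5-chlorophenyl]-2-[4-(benzyloxy)phenyl]-4H-chromen-4-one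
Conditions: Pd(PPh3)4 (cat.), Na2CO3, DME/H2O, 85 °C
Reagents that add atoms: none
Why: Suzuki–Miyaura coupling should occur only at the activated C3–I bond, because triphenylphosphine-ligated zerovalent palladium does not insert into the aryl C–Cl bond, which is kept as the handle for the next step.

Step 6
Reactants: 10 5,7-bis(benzyloxy)-3-[2-(benzyloxy)-5-chlorophenyl]-2-[4-(benzyloxy)phenyl]-4H-chromen-4-one
Product: 11 5,7-bis(benzyloxy)-3-[2-(benzyloxy)-5-(4,4,5,5-tetramethyl-1,3,2-dioxaborolan-2-yl)phenyl]-2-[4-(benzyloxy)phenyl]-4H-chromen-4-one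
Conditions: Pd2(dba)3 (cat.), XPhos, B2pin2, KOAc, 1,4-dioxane, 110 °C
Reagents that add atoms: bis(pinacolato)diboron, CC1(C)OB(OC1(C)C)B1OC(C)(C)C(C)(C)O1
Why: Miyaura borylation with a bulky dialkylbiarylphosphine should activate the unhindered, electron-rich aryl chloride and place boron by ipso substitution para to the benzyloxy group.

Step 7
Reactants: 4 5-(benzyloxy)-7-methoxy-4H-chromen-4-one (2.5 equiv); 11 5,7-bis(benzyloxy)-3-[2-(benzyloxy)-5-(4,4,5,5-tetramethyl-1,3,2-dioxaborolan-2-yl)phenyl]-2-[4-(benzyloxy)phenyl]-4H-chromen-4-one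
Product: 13 5,7-bis(benzyloxy)-3-{2-(benzyloxy)-5-[5-(benzyloxy)-7-methoxy-4-oxo-4H-chromen-2-yl]phenyl}-2-[4-(benzyloxy)phenyl]-4H-chromen-4-one, via flavanone 12 (not isolated)
Conditions: Pd(OCOCF3)2 (15 mol %), 5-nitro-1,10-phenanthroline (20 mol %), O2 (1 atm), DMSO, 100 °C
Reagents that add atoms: none
Why: The aryl group of 11 is transferred from boron to phenanthroline-ligated divalent palladium, the aryl–palladium species inserts the C2=C3 bond of ring C of 4 syn with aryl going to C2 (the β-carbon of the vinylogous ester O1–C2=C3–C4=O) and palladium to C3 as a C4 palladium enolate, protonolysis gives flavanone 12, and the same catalyst dehydrogenates 12 through the palladium enolate and β-hydride elimination from C2 while O2 returns zerovalent palladium to the divalent state. The closest known reaction type is the divalent-palladium-catalysed oxidative boron-Heck arylation (conjugate addition then dehydrogenation) of chromones and chromanones with arylboronic esters to give flavones. No ring is closed in this step. No stereocentre is kept, since C2 of 12 forms as a racemate and becomes sp2 again on dehydrogenation. The step needs C2 over C3 regioselectivity, which the polarisation of the enone and enolate formation at C3–C4 should secure, and transfer of the correct aryl carbon, which the position of the C–B bond para to the benzyloxy group secures. Chemoselectivity rests on the second pyranone in 11 being fully substituted at C2 and C3, so that only 4 can accept the aryl group, and the excess of the simple chromone 4 should favour cross-coupling over homocoupling or oxidation of the boronate.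

Step 8
Reactants: 13 5,7-bis(benzyloxy)-3-{2-(benzyloxy)-5-[5-(benzyloxy)-7-methoxy-4-oxo-4H-chromen-2-yl]phenyl}-2-[4-(benzyloxy)phenyl]-4H-chromen-4-one
Product: 14 5,7-dihydroxy-3-[2-hydroxy-5-(5-hydroxy-7-methoxy-4-oxo-4H-chromen-2-yl)phenyl]-2-(4-hydroxyphenyl)-4H-chromen-4-one (target)
Conditions: H2 (1 atm), palladium on carbon (10 % Pd/C), THF/MeOH, rt
Reagents that add atoms: none
Why: Catalytic hydrogenolysis should cleave the five benzyl ethers while the aryl methyl ether is inert and the conjugated pyranone C2=C3 bonds are not reduced under these mild conditions.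

**Compound list**

1 | 1-(2,6-dihydroxy-4-methoxyphenyl)ethanone | CC(=O)c1c(O)cc(OC)cc1O | starting material
2 | 1-[2-(benzyloxy)-6-hydroxy-4-methoxyphenyl]ethanone | CC(=O)c1c(O)cc(OC)cc1OCc1ccccc1 | intermediate
3 | (E)-1-[2-(benzyloxy)-6-hydroxy-4-methoxyphenyl]-3-(dimethylamino)prop-2-en-1-one (enaminone, formed in the flask in step 2) | CN(C)/C=C/C(=O)c1c(O)cc(OC)cc1OCc1ccccc1 | intermediate
4 | 5-(benzyloxy)-7-methoxy-4H-chromen-4-one | COc1cc(OCc2ccccc2)c2c(=O)ccoc2c1 | intermediate
5 | apigenin, 5,7-dihydroxy-2-(4-hydroxyphenyl)-4H-chromen-4-one | O=c1cc(-c2ccc(O)cc2)oc2cc(O)cc(O)c12 | starting material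
6 | 5,7-bis(benzyloxy)-2-[4-(benzyloxy)phenyl]-4H-chromen-4-one | O=c1cc(-c2ccc(OCc3ccccc3)cc2)oc2cc(OCc3ccccc3)cc(OCc3ccccc3)c12 | intermediate
7 | 5,7-bis(benzyloxy)-2-[4-(benzyloxy)phenyl]-3-lithio-4H-chromen-4-one (3-lithioflavone, formed in the flask in step 4) | [Li]c1c(-c2ccc(OCc3ccccc3)cc2)oc2cc(OCc3ccccc3)cc(OCc3ccccc3)c2c1=O | intermediate
8 | 5,7-bis(benzyloxy)-2-[4-(benzyloxy)phenyl]-3-iodo-4H-chromen-4-one | O=c1c(I)c(-c2ccc(OCc3ccccc3)cc2)oc2cc(OCc3ccccc3)cc(OCc3ccccc3)c12 | intermediate
9 | [2-(benzyloxy)-5-chlorophenyl]boronic acid | OB(O)c1cc(Cl)ccc1OCc1ccccc1 | starting material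
10 | 5,7-bis(benzyloxy)-3-[2-(benzyloxy)-5-chlorophenyl]-2-[4-(benzyloxy)phenyl]-4H-chromen-4-one | Clc1ccc(OCc2ccccc2)c(-c2c(-c3ccc(OCc4ccccc4)cc3)oc3cc(OCc4ccccc4)cc(OCc4ccccc4)c3c2=O)c1 | intermediate
11 | 5,7-bis(benzyloxy)-3-[2-(benzyloxy)-5-(4,4,5,5-tetramethyl-1,3,2-dioxaborolan-2-yl)phenyl]-2-[4-(benzyloxy)phenyl]-4H-chromen-4-one | CC1(C)OB(OC1(C)C)c1ccc(OCc2ccccc2)c(-c2c(-c3ccc(OCc4ccccc4)cc3)oc3cc(OCc4ccccc4)cc(OCc4ccccc4)c3c2=O)c1 | intermediate
12 | racemic 5,7-bis(benzyloxy)-3-{2-(benzyloxy)-5-[5-(benzyloxy)-7-methoxy-4-oxochroman-2-yl]phenyl}-2-[4-(benzyloxy)phenyl]-4H-chromen-4-one (flavanone, formed in the flask in step 7) | COc1cc(OCc2ccccc2)c2C(=O)CC(c3ccc(OCc4ccccc4)c(-c4c(-c5ccc(OCc6ccccc6)cc5)oc5cc(OCc6ccccc6)cc(OCc6ccccc6)c5c4=O)c3)Oc2c1 | intermediate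
13 | 5,7-bis(benzyloxy)-3-{2-(benzyloxy)-5-[5-(benzyloxy)-7-methoxy-4-oxo-4H-chromen-2-yl]phenyl}-2-[4-(benzyloxy)phenyl]-4H-chromen-4-one | COc1cc(OCc2ccccc2)c2c(=O)cc(-c3ccc(OCc4ccccc4)c(-c4c(-c5ccc(OCc6ccccc6)cc5)oc5cc(OCc6ccccc6)cc(OCc6ccccc6)c5c4=O)c3)oc2c1 | intermediate
14 | 5,7-dihydroxy-3-[2-hydroxy-5-(5-hydroxy-7-methoxy-4-oxo-4H-chromen-2-yl)phenyl]-2-(4-hydroxyphenyl)-4H-chromen-4-one | COc1cc(O)c2c(=O)cc(-c3ccc(O)c(-c4c(-c5ccc(O)cc5)oc5cc(O)cc(O)c5c4=O)c3)oc2c1 | target

**Step count**

Total steps: 8. Longest linear sequence: 6 steps (5 → 6 → 8 → 10 → 11 → 13 → 14, steps 3 to 8).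

**Steps most likely to fail**

Step 7. Oxidative homocoupling, protodeboronation or oxidation of the valuable boronate may outrun insertion into the electron-rich 5,7-dioxygenated chromone, and dehydrogenation of the flavanone may stall. The fallback builds ring C of the methoxyflavone from open-chain pieces instead of arylating a finished chromone. It sets out from 8 (and uses 2) and comes back at 13. Commercial 4-(benzyloxy)-3-bromobenzaldehyde would be borylated (B2pin2, PdCl2(dppf), KOAc, dioxane, 90 °C) to 4-(benzyloxy)-3-(4,4,5,5-tetramethyl-1,3,2-dioxaborolan-2-yl)benzaldehyde F1. Suzuki–Miyaura coupling of F1 with iodide 8 (Pd(PPh3)4, Na2CO3, DME/H2O, 85 °C) should give 4-(benzyloxy)-3-{5,7-bis(benzyloxy)-2-[4-(benzyloxy)phenyl]-4-oxo-4H-chromen-3-yl}benzaldehyde F2. Claisen–Schmidt condensation of F2 with acetophenone 2 (KOH, EtOH/THF, rt) should give the 2'-hydroxychalcone (E)-1-[2-(benzyloxy)-6-hydroxy-4-methoxyphenyl]-3-(4-(benzyloxy)-3-{5,7-bis(benzyloxy)-2-[4-(benzyloxy)phenyl]-4-oxo-4H-chromen-3-yl}phenyl)prop-2-en-1-one F3. Oxidative cyclisation of F3 (I2 cat., DMSO, 130 °C) should then close ring C and return the route at 13.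

Step 5. Transmetalation at the crowded palladium centre (C3 flanked by the C2 aryl group and the C4 carbonyl, with an ortho-benzyloxy boronic acid) may be slow, so that protodeiodination of the iodide or protodeboronation of the boronic acid takes over. The fallback reverses the polarity with a Negishi coupling. It sets out from 6 and comes back at 10. Flavone 6 would be lithiated as in step 4 (giving 7) and transmetalated with ZnCl2 in THF to 5,7-bis(benzyloxy)-2-[4-(benzyloxy)phenyl]-3-(chlorozincio)-4H-chromen-4-one F4, which is not isolated. F4 would be coupled (Pd(PPh3)4, THF, 50 °C) with 1-(benzyloxy)-4-chloro-2-iodobenzene F5, itself made from commercial 4-chloro-2-iodophenol with BnBr and K2CO3 in DMF. The C–I bond should react and the C–Cl bond stay, giving 10.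

Step 8. The trisubstituted C2=C3 bond of ring C of the methoxyflavone may be over-reduced, or debenzylation may stall as partly deprotected material precipitates. The fallback removes the benzyl groups without hydrogen. It sets out from 13 and comes back at 14. Treatment of 13 with BCl3 and pentamethylbenzene as cation scavenger in CH2Cl2 at −78 °C should cleave all five benzyl ethers, while the non-chelated 7-methyl ether should survive at this temperature. No new compound arises on the way (F0).

**Further compounds**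

F1 | step 7 | 4-(benzyloxy)-3-(4,4,5,5-tetramethyl-1,3,2-dioxaborolan-2-yl)benzaldehyde | O=Cc1ccc(OCc2ccccc2)c(B2OC(C)(C)C(C)(C)O2)c1
F2 | step 7 | 4-(benzyloxy)-3-{5,7-bis(benzyloxy)-2-[4-(benzyloxy)phenyl]-4-oxo-4H-chromen-3-yl}benzaldehyde | O=Cc1ccc(OCc2ccccc2)c(-c2c(-c3ccc(OCc4ccccc4)cc3)oc3cc(OCc4ccccc4)cc(OCc4ccccc4)c3c2=O)c1
F3 | step 7 | (E)-1-[2-(benzyloxy)-6-hydroxy-4-methoxyphenyl]-3-(4-(benzyloxy)-3-{5,7-bis(benzyloxy)-2-[4-(benzyloxy)phenyl]-4-oxo-4H-chromen-3-yl}phenyl)prop-2-en-1-one | COc1cc(O)c(C(=O)/C=C/c2ccc(OCc3ccccc3)c(-c3c(-c4ccc(OCc5ccccc5)cc4)oc4cc(OCc5ccccc5)cc(OCc5ccccc5)c4c3=O)c2)c(OCc2ccccc2)c1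
F4 | step 5 | 5,7-bis(benzyloxy)-2-[4-(benzyloxy)phenyl]-3-(chlorozincio)-4H-chromen-4-one | Cl[Zn]c1c(-c2ccc(OCc3ccccc3)cc2)oc2cc(OCc3ccccc3)cc(OCc3ccccc3)c2c1=O
F5 | step 5 | 1-(benzyloxy)-4-chloro-2-iodobenzene | Clc1ccc(OCc2ccccc2)c(I)c1
F0 | step 8 | none | none
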